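**Remark on the target.** The SMILES has (1R,2S) in one ring and (1'S,2'R) in the other, with both exocyclic alkenes Z. The compound is therefore the achiral meso diastereomer; "single enantiomer" is read as "this single stereoisomer", and the route must pair two mirror-image halves.

## Structural features

The target is built from two constitutionally identical halves: two cyclohexane rings (C1–C6 and C1'–C6') joined through C3 and C3' by a four-carbon bridge, C3=C7–C8–C8'–C7'=C3', so that the centre is a skipped 1,5-diene. Both exocyclic trisubstituted alkenes are Z, with the bridge carbon C8 cis to the carbinol carbon C2 and not to the ring methylene C4, which is the more crowded and less stable arrangement. In each ring the quaternary C1 (methyl and the acyl group C9(=O)–C10H2–C11H=C12Me2) stands next to the secondary allylic carbinol C2, with hydroxyl and acyl cis on the ring. The two stereodiads have opposite configuration (1R,2S and 1'S,2'R), so the molecule is the centrosymmetric meso diastereomer; the diads are eight bonds apart, too far to influence each other or to make the meso and C2-symmetric diastereomers separable. Fragile groups are the β-hydroxy ketone of each half (retro-aldol cleavage of C1–C2 with base), the β,γ-unsaturated ketone with its doubly activated C10H2 (migration into conjugation) and the allylic alcohol C2–OH (ionisation with acid). The real difficulty is threefold: the quaternary C1 next to C2 with the cis relation, the contra-thermodynamic Z alkenes, and the heterochiral pairing of the halves, since dimerising one enantiomer gives the wrong diastereomer and dimerising a racemate gives both. The key step exploits the 1,3-relation O=C9–C1(CH3)–C2–OH: it is read as the product of a semipinacol shift in which the C1–CH3 bond is formed by migration of a methyl group from C9 to C1 while a C1–O oxirane bond is broken and the C2–O bond is kept.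

These atom labels (C1–C12, primed in the second half) are used for all intermediates.

## Logic of the disconnections

**23 from 22.** The two O–Si bonds at C2 and C2' are cut last. The free aldol units cannot be carried through base, so both hydroxyls stay capped until the end. The forward step must be a non-basic, only weakly acidic desilylation.

**22 from 18 and 19.** The C10–C11 and C10'–C11' bonds (sp3–sp2) are cut, which turns both β,γ-unsaturated ketones into acetyl groups. The acidic, isomerisation-prone C10H2 groups would not survive the ylides used earlier, whereas an acetyl group on a quaternary carbon has only one enolisable position. Eight carbons and the most base-sensitive unit are removed in one two-directional operation. The forward step must stop at mono-alkenylation of each methyl group and protonate the resulting dienolates at C10.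

**18 from 16 and 11.** The C3'=C7' double bond is cut. This is where a half of one configuration meets a half of the other, so the meso relation is built by construction. The cut is unsymmetrical in time: one half carries phosphorus, the other the carbonyl. The forward step must give the Z alkene, react at the ring carbonyl and not at the acetyl groups, and leave C2' untouched.

**16 from 15 from 14.** C–P, C–I and C–O bonds at C7' are exchanged. These two functional group changes turn the oxygen terminus of the first olefination into the phosphorus terminus of the second, which is what lets the two olefinations use different partners.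

**14 from 10 and 12.** The C3=C7 double bond is cut, with the same demands as above. 12 brings all four bridge carbons (C7, C8, C8', C7') with the two ends already differentiated.

**10 from 8, and 11 from 9.** O–Si bonds. The silyl ether also supplies the α-oxygen substituent on which the Z selectivity of both olefinations rests.

**8 from 6, and 9 from 7 (key disconnection).** The C1–CH3 bond is cut and the methyl group is returned to C9, while C1 and C2 are bridged by oxygen. The quaternary centre and the carbinol of a half become a cis-fused oxirane next to a dimethylcarbinol. The cut is made here because the forward 1,2-shift is stereospecific: it fixes hydroxyl cis to acyl without enolate chemistry, auxiliary or diastereoselective reduction, and it leaves the ring carbonyl C3 where the olefination needs it. Two adjacent stereocentres, one quaternary, collapse to the two carbons of a flat enone. The forward step must let the methyl shift outrun acyl shift, hydride shift and elimination. The same disconnection is applied to both antipodes.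

**6 and 7 from 5.** The two C–O bonds of the oxirane are cut. One achiral enone serves both series. Because the target is meso, both antipodes are needed in equal amounts, and it does not matter which catalyst gives which, only that the two batches are opposite and enantiopure.

**5 from 3, 3 from 2, 2 from 1.** The C3=O group is traced back to an aryl methyl ether (enol ether hydrolysis, Birch reduction), which fixes the 1,3-relation of C3 and C1 from the meta substitution of 1. One C9–CH3 bond is cut to reach the commercial ketone 1.

## Other disconnections considered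

**Alternative 1:** (the first that comes to mind) Cut the central C8–C8' bond, because the molecule looks like a dimer, and close each ring by an intramolecular aldol addition. The forward key step would be alkylation of the lithiated allylic sulfone A2 with the allylic bromide A1, then reductive desulfonylation (or reductive homocoupling of A1 alone). Homocoupling of one enantiomer can only give the C2-symmetric diastereomer, and a racemate would give both diastereomers. A1 and A2 would therefore have to come from opposite enantiomeric series, so the economy of a dimerisation is lost. Allylic anions and halides of this type can also lose the Z geometry, react at C3, or shift the double bond on desulfonylation. The aldol ring closure would need a Z enal and a tetrasubstituted enolate next to the more acidic C10H2. The chosen plan fixes the C1/C2 diad stereospecifically and forms no bond at an allylic carbon.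

**Alternative 2:** Cut both C3=C7 bonds at once: a three-component double Wittig reaction of the bis-ylide from the bis-phosphonium salt A3 with two molecules of a ring ketone. This is the shortest union on paper. The two olefinations are independent events, however: one enantiomer of the ketone would give only the C2-symmetric isomer, and the racemate a statistical mixture of meso and C2 forms that differ only at centres eight bonds apart. The chosen plan keeps the same bond-forming reaction but runs it in two separate steps on 10 and 11, which costs two functional group changes and makes the meso pairing certain.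

**Alternative 3:** Cut both C1–C2 ring bonds (retro-aldol) to the acyclic (2Z,6Z)-dienedial A4, and close both rings by a two-fold 6-(enolexo) aldol addition. The aldol retron is obvious, but the enolate needed is the tetrasubstituted one at the α-methyl carbon, in competition with the doubly activated C10H2. A Z enal is expected to isomerise to E under the same basic conditions. Each ring would also choose its configuration independently, so the meso/C2 question stays open. The semipinacol route sets the same diad from an oxirane with no enolate and no reversible step.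

Key step: step 6

## Steps

**Step 1**
Reactants: 1 3'-methoxyacetophenone
Product: 2 2-(3-methoxyphenyl)propan-2-ol
Conditions: MeMgBr (1.3 equiv), THF, 0 °C to rt; sat. aq. NH4Cl
Reagents that add atoms: methylmagnesium bromide, C[Mg]Br
Why: Grignard 1,2-addition to the aryl ketone should give the tertiary benzylic alcohol; it supplies the future C9 with two identical methyl groups, one of which becomes the C1 methyl and the other C10, and no stereocentre is formed.

**Step 2**
Reactants: 2 2-(3-methoxyphenyl)propan-2-ol
Product: 3 2-(5-methoxycyclohexa-1,4-dien-1-yl)propan-2-ol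
Conditions: Li (5 equiv), liq. NH3/THF, t-BuOH, −78 to −33 °C; solid NH4Cl
Reagents that add atoms: none
Why: Birch reduction of an arene with one donor and one alkyl-type substituent gives the 1,4-diene with both substituents on sp2 carbons, which places the future carbonyl carbon C3 1,3 to C1; the benzylic C–O bond should survive because it is present as the lithium alkoxide and t-BuOH protonates the radical anion faster than C–O cleavage.

**Step 3**
Reactants: 3 2-(5-methoxycyclohexa-1,4-dien-1-yl)propan-2-ol
Product: 5 3-(2-hydroxypropan-2-yl)cyclohex-2-en-1-one, via β,γ-unsaturated ketone 4 (not isolated)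
Conditions: oxalic acid, THF/H2O, rt; then DBU (0.2 equiv), CH2Cl2, rt
Reagents that add atoms: water, O
Why: Mild acid hydrolysis of the enol ether gives the β,γ-unsaturated ketone and a catalytic amine base moves the double bond into the only conjugated position (C1=C2); oxalic acid is chosen over mineral acid so that the tertiary allylic alcohol is not ionised.

**Step 4**
Reactants: 5 3-(2-hydroxypropan-2-yl)cyclohex-2-en-1-one
Product: 6 (1R,6R)-6-(2-hydroxypropan-2-yl)-7-oxabicyclo[4.1.0]heptan-2-one
Conditions: 9-amino-9-deoxy-epi-quinidine (10 mol%), TFA (20 mol%), 50% aq. H2O2 (1.5 equiv), 1,4-dioxane, 30–50 °C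
Reagents that add atoms: hydrogen peroxide, OO
Why: Amine-catalysed asymmetric Weitz–Scheffer epoxidation of a cyclic enone: the primary amine forms an iminium ion, hydroperoxide adds to C1 and the enamine closes the necessarily cis-fused oxirane, the cinchona scaffold choosing the face and so setting C1 and C2 together. Which antipode a given catalyst delivers is immaterial, because both are needed in equal amounts and the two batches only have to be opposite.

**Step 5**
Reactants: 5 3-(2-hydroxypropan-2-yl)cyclohex-2-en-1-one
Product: 7 (1S,6S)-6-(2-hydroxypropan-2-yl)-7-oxabicyclo[4.1.0]heptan-2-one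
Conditions: 9-amino-9-deoxy-epi-quinine (10 mol%), TFA (20 mol%), 50% aq. H2O2 (1.5 equiv), 1,4-dioxane, 30–50 °C
Reagents that add atoms: hydrogen peroxide, OO
Why: Same iminium-catalysed epoxidation as step 4 with the pseudo-enantiomeric catalyst, which should deliver the mirror-image oxirane.

**Step 6**
Reactants: 6 (1R,6R)-6-(2-hydroxypropan-2-yl)-7-oxabicyclo[4.1.0]heptan-2-one
Product: 8 (2R,3R)-3-acetyl-2-hydroxy-3-methylcyclohexan-1-one
Conditions: BF3·OEt2 (0.3 equiv), CH2Cl2, −78 to −30 °C; cold Et3N then aq. NaHCO3
Reagents that add atoms: none
Why: Type-3 semipinacol rearrangement of a tertiary α-hydroxy epoxide (2,3-epoxy alcohol to β-hydroxy ketone), the closest known reaction type being the Lewis-acid rearrangement of (1,2-epoxycycloalkyl)carbinols to 2-acylcycloalkanols. BF3 binds the oxirane oxygen, the C1–O bond (tertiary, β to the ring carbonyl C3, whereas C2–O cleavage would put positive charge α to C=O) lengthens, and a methyl group on C9 that lies antiperiplanar to that bond migrates to C1 while the carbinol oxygen becomes the C9 carbonyl. No ring is closed; the oxirane is opened and the six-membered ring is kept. The new quaternary centre C1 is set by the invertive anti migration: methyl enters on the face opposite the oxirane oxygen, so C9 is pushed to the face of the oxygen that stays on C2, which gives hydroxyl cis to acyl. C2 keeps its configuration because its C–O bond is not touched, so the enantiopurity of the epoxide is carried over. The selectivity needed is methyl shift over 1,2-shift of the ring acyl carbon C3 (ring contraction, as in simple β,β-disubstituted epoxy ketones), hydride shift from C2 and proton loss to the diosphenol. It is secured because only a C–CH3 bond of the freely rotating carbinol can be antiperiplanar to the breaking bond from the start, so its migration can be concerted and is pushed by the hydroxyl lone pair, whereas the C2–C3 and C2–H bonds sit at about 110° to it and need full ionisation first, which low temperature and a sub-stoichiometric Lewis acid disfavour. The two methyl groups on C9 are identical, so no question of migratory aptitude arises.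

**Step 7**
Reactants: 7 (1S,6S)-6-(2-hydroxypropan-2-yl)-7-oxabicyclo[4.1.0]heptan-2-one
Product: 9 (2S,3S)-3-acetyl-2-hydroxy-3-methylcyclohexan-1-one
Conditions: BF3·OEt2 (0.3 equiv), CH2Cl2, −78 to −30 °C; cold Et3N then aq. NaHCO3
Reagents that add atoms: none
Why: Mirror-image run of step 6: the same stereospecific anti methyl shift (semipinacol rearrangement) should convert the (1S,6S)-epoxide into the (2S,3S)-ketol with hydroxyl cis to acetyl.

**Step 8**
Reactants: 8 (2R,3R)-3-acetyl-2-hydroxy-3-methylcyclohexan-1-one
Product: 10 (2R,3R)-3-acetyl-3-methyl-2-[(triethylsilyl)oxy]cyclohexan-1-one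
Conditions: TESOTf (1.2 equiv), 2,6-lutidine (2 equiv), CH2Cl2, −78 °C
Reagents that add atoms: triethylsilyl trifluoromethanesulfonate, CC[Si](CC)(CC)OS(=O)(=O)C(F)(F)F
Why: Silylation of a hindered secondary alcohol with a silyl triflate and a hindered pyridine base; at low temperature O-silylation should outrun silyl enol ether formation. The ether blocks retro-aldol cleavage in all later basic steps and supplies the α-oxygen substituent that directs the olefination; no stereocentre is touched.

**Step 9**
Reactants: 9 (2S,3S)-3-acetyl-2-hydroxy-3-methylcyclohexan-1-one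
Product: 11 (2S,3S)-3-acetyl-3-methyl-2-[(triethylsilyl)oxy]cyclohexan-1-one
Conditions: TESOTf (1.2 equiv), 2,6-lutidine (2 equiv), CH2Cl2, −78 °C
Reagents that add atoms: triethylsilyl trifluoromethanesulfonate, CC[Si](CC)(CC)OS(=O)(=O)C(F)(F)F
Why: Same O-silylation as step 8 on the antipode.

**Step 10**
Reactants: 10 (2R,3R)-3-acetyl-3-methyl-2-[(triethylsilyl)oxy]cyclohexan-1-one; 12 (4-hydroxybutyl)triphenylphosphonium bromide
Product: 14 1-[(1R,2S,3Z)-3-(4-hydroxybutylidene)-1-methyl-2-[(triethylsilyl)oxy]cyclohexyl]ethan-1-one, via ylide alkoxide 13 (not isolated)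
Conditions: 12 (1.2 equiv), KHMDS (2.4 equiv), THF/HMPA, −78 to 0 °C; then 10, −78 °C to rt; sat. aq. NH4Cl
Reagents that add atoms: none
Why: Wittig olefination of an α-alkoxy ketone with a non-stabilised ylide under lithium-free conditions, a reaction known to give the trisubstituted alkene with the ylide chain cis to the oxygenated α-carbon (here C8 cis to C2, Z). The ring carbonyl should react before the acetyl group because it is a cyclohexanone activated by the α-silyloxy group, whereas the acetyl carbonyl is flanked by the quaternary C1; the primary hydroxyl rides through as its potassium alkoxide.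

**Step 11**
Reactants: 14 1-[(1R,2S,3Z)-3-(4-hydroxybutylidene)-1-methyl-2-[(triethylsilyl)oxy]cyclohexyl]ethan-1-one
Product: 15 1-[(1R,2S,3Z)-3-(4-iodobutylidene)-1-methyl-2-[(triethylsilyl)oxy]cyclohexyl]ethan-1-one
Conditions: I2 (1.3 equiv), PPh3 (1.3 equiv), imidazole (2 equiv), CH2Cl2, 0 °C
Reagents that add atoms: iodine, II
Why: Appel-type iodination: the primary alcohol is displaced as its oxyphosphonium ion by iodide (SN2); the silyl ether, the ketone and the Z alkene should be inert under these imidazole-buffered conditions.

**Step 12**
Reactants: 15 1-[(1R,2S,3Z)-3-(4-iodobutylidene)-1-methyl-2-[(triethylsilyl)oxy]cyclohexyl]ethan-1-one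
Product: 16 {(4Z)-4-[(2S,3R)-3-acetyl-3-methyl-2-[(triethylsilyl)oxy]cyclohexylidene]butyl}triphenylphosphonium iodide
Conditions: PPh3 (2 equiv), MeCN, 70 °C
Reagents that add atoms: triphenylphosphine, c1ccc(cc1)P(c1ccccc1)c1ccccc1
Why: SN2 quaternisation of triphenylphosphine by the primary iodide; no acid or base is generated, so the silyl ether and the alkene geometry should be kept.

**Step 13**
Reactants: 16 {(4Z)-4-[(2S,3R)-3-acetyl-3-methyl-2-[(triethylsilyl)oxy]cyclohexylidene]butyl}triphenylphosphonium iodide; 11 (2S,3S)-3-acetyl-3-methyl-2-[(triethylsilyl)oxy]cyclohexan-1-one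
Product: 18 1-[(1R,2S,3Z)-3-{4-[(1Z,2R,3S)-3-acetyl-3-methyl-2-[(triethylsilyl)oxy]cyclohexylidene]butylidene}-1-methyl-2-[(triethylsilyl)oxy]cyclohexyl]ethan-1-one (meso), via phosphorus ylide 17 (not isolated)
Conditions: KHMDS (1.0 equiv), THF/HMPA, −78 °C; then 11 (1.1 equiv), −78 °C to rt
Reagents that add atoms: none
Why: Second Z-selective Wittig olefination of an α-silyloxy cyclohexanone, now with the mirror-image ketone; this step joins a (1R,2S) half to a (1'S,2'R) half and so makes the meso relation by construction. The base should deprotonate the phosphonium carbon before the less acidic acetyl groups, and geometry and chemoselectivity follow the reasoning of step 10.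

**Step 14**
Reactants: 18 meso bis(methyl ketone) bis(triethylsilyl ether) (name as in step 13); 19 1-bromo-2-methylprop-1-ene
Product: 22 1-[(1R,2S,3Z)-1-methyl-3-{4-[(1Z,2R,3S)-3-methyl-3-(4-methylpent-3-enoyl)-2-[(triethylsilyl)oxy]cyclohexylidene]butylidene}-2-[(triethylsilyl)oxy]cyclohexyl]-4-methylpent-3-en-1-one, via bis(lithium enolate) 20 (not isolated), via bis(lithium dienolate) 21 (not isolated)
Conditions: LiHMDS (4.5 equiv), Pd2(dba)3 (5 mol%), Q-Phos (12 mol%), 19 (2.6 equiv), THF, rt to 50 °C; then AcOH in THF, −78 °C
Reagents that add atoms: none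
Why: Palladium-catalysed α-alkenylation of ketone enolates with an alkenyl bromide (oxidative addition, transmetallation of the lithium enolate, C–C reductive elimination), run at both ends at once. Each acetyl group has a single enolisable position because C1 is quaternary, and the product, more acidic at C10, is held as the dienolate by the excess base, which should prevent a second coupling. Kinetic protonation of the dienolate at C10 on cold acidic quench should give the β,γ-unsaturated ketone and not the conjugated isomer.

**Step 15**
Reactants: 22 bis(triethylsilyl ether) of the target (name as in step 14)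
Product: 23 1-[(1R,2S,3Z)-2-hydroxy-3-{4-[(1Z,2R,3S)-2-hydroxy-3-methyl-3-(4-methylpent-3-enoyl)cyclohexylidene]butylidene}-1-methylcyclohexyl]-4-methylpent-3-en-1-one (meso; CNP0297042.2)
Conditions: HF·pyridine, pyridine, THF, 0 °C to rt; aq. NaHCO3 at 0 °C
Reagents that add atoms: none
Why: Fluoride-mediated cleavage of both silyl ethers under pyridine-buffered, weakly acidic conditions. Base is avoided so that the liberated aldol units do not undergo retro-aldol cleavage and the β,γ-unsaturated ketones do not conjugate, and the acidity should be too low to ionise the allylic alcohols.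

## Compound list

1 | 3'-methoxyacetophenone | COc1cccc(c1)C(C)=O | starting material
2 | 2-(3-methoxyphenyl)propan-2-ol | COc1cccc(c1)C(C)(C)O | intermediate
3 | 2-(5-methoxycyclohexa-1,4-dien-1-yl)propan-2-ol | COC1=CCC=C(C1)C(C)(C)O | intermediate
4 | 3-(2-hydroxypropan-2-yl)cyclohex-3-en-1-one | O=C1CCC=C(C1)C(C)(C)O | intermediate (not isolated)
5 | 3-(2-hydroxypropan-2-yl)cyclohex-2-en-1-one | CC(C)(O)C1=CC(=O)CCC1 | intermediate
6 | (1R,6R)-6-(2-hydroxypropan-2-yl)-7-oxabicyclo[4.1.0]heptan-2-one | CC(C)(O)[C@@]12CCCC(=O)[C@@H]1O2 | intermediate
7 | (1S,6S)-6-(2-hydroxypropan-2-yl)-7-oxabicyclo[4.1.0]heptan-2-one | CC(C)(O)[C@]12CCCC(=O)[C@H]1O2 | intermediate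
8 | (2R,3R)-3-acetyl-2-hydroxy-3-methylcyclohexan-1-one | CC(=O)[C@]1(C)CCCC(=O)[C@@H]1O | intermediate
9 | (2S,3S)-3-acetyl-2-hydroxy-3-methylcyclohexan-1-one | CC(=O)[C@@]1(C)CCCC(=O)[C@H]1O | intermediate
10 | (2R,3R)-3-acetyl-3-methyl-2-[(triethylsilyl)oxy]cyclohexan-1-one | CC(=O)[C@]1(C)CCCC(=O)[C@@H]1O[Si](CC)(CC)CC | intermediate
11 | (2S,3S)-3-acetyl-3-methyl-2-[(triethylsilyl)oxy]cyclohexan-1-one | CC(=O)[C@@]1(C)CCCC(=O)[C@H]1O[Si](CC)(CC)CC | intermediate
12 | (4-hydroxybutyl)triphenylphosphonium bromide (if not bought, one step from THF and Ph3P·HBr) | OCCCC[P+](c1ccccc1)(c1ccccc1)c1ccccc1.[Br-] | starting material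
13 | potassium 4-(triphenyl-λ5-phosphanylidene)butan-1-olate | [K+].[O-]CCCC=P(c1ccccc1)(c1ccccc1)c1ccccc1 | intermediate (not isolated)
14 | 1-[(1R,2S,3Z)-3-(4-hydroxybutylidene)-1-methyl-2-[(triethylsilyl)oxy]cyclohexyl]ethan-1-one | CC(=O)[C@]1(C)CCC/C(=C/CCCO)[C@@H]1O[Si](CC)(CC)CC | intermediate
15 | 1-[(1R,2S,3Z)-3-(4-iodobutylidene)-1-methyl-2-[(triethylsilyl)oxy]cyclohexyl]ethan-1-one | CC(=O)[C@]1(C)CCC/C(=C/CCCI)[C@@H]1O[Si](CC)(CC)CC | intermediate
16 | {(4Z)-4-[(2S,3R)-3-acetyl-3-methyl-2-[(triethylsilyl)oxy]cyclohexylidene]butyl}triphenylphosphonium iodide | CC(=O)[C@]1(C)CCC/C(=C/CCC[P+](c2ccccc2)(c2ccccc2)c2ccccc2)[C@@H]1O[Si](CC)(CC)CC.[I-] | intermediate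
17 | 1-[(1R,2S,3Z)-1-methyl-2-[(triethylsilyl)oxy]-3-[4-(triphenyl-λ5-phosphanylidene)butylidene]cyclohexyl]ethan-1-one | CC(=O)[C@]1(C)CCC/C(=C/CCC=P(c2ccccc2)(c2ccccc2)c2ccccc2)[C@@H]1O[Si](CC)(CC)CC | intermediate (not isolated)
18 | 1-[(1R,2S,3Z)-3-{4-[(1Z,2R,3S)-3-acetyl-3-methyl-2-[(triethylsilyl)oxy]cyclohexylidene]butylidene}-1-methyl-2-[(triethylsilyl)oxy]cyclohexyl]ethan-1-one (meso) | CC(=O)[C@]1(C)CCC/C(=C/CC/C=C2/CCC[C@](C)(C(C)=O)[C@@H]2O[Si](CC)(CC)CC)[C@@H]1O[Si](CC)(CC)CC | intermediate
19 | 1-bromo-2-methylprop-1-ene | CC(C)=CBr | starting material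
20 | dilithium bis(enolate) of 18 (both acetyl groups as C9(OLi)=C10H2) | [Li+].[Li+].C=C([O-])[C@]1(C)CCC/C(=C/CC/C=C2/CCC[C@](C)(C([O-])=C)[C@@H]2O[Si](CC)(CC)CC)[C@@H]1O[Si](CC)(CC)CC | intermediate (not isolated)
21 | dilithium bis(dienolate) of 22 (both side chains as C9(OLi)=C10H–C11H=C12Me2) | [Li+].[Li+].CC(C)=CC=C([O-])[C@]1(C)CCC/C(=C/CC/C=C2/CCC[C@](C)(C([O-])=CC=C(C)C)[C@@H]2O[Si](CC)(CC)CC)[C@@H]1O[Si](CC)(CC)CC | intermediate (not isolated)
22 | 1-[(1R,2S,3Z)-1-methyl-3-{4-[(1Z,2R,3S)-3-methyl-3-(4-methylpent-3-enoyl)-2-[(triethylsilyl)oxy]cyclohexylidene]butylidene}-2-[(triethylsilyl)oxy]cyclohexyl]-4-methylpent-3-en-1-one (meso) | CC(C)=CCC(=O)[C@]1(C)CCC/C(=C/CC/C=C2/CCC[C@](C)(C(=O)CC=C(C)C)[C@@H]2O[Si](CC)(CC)CC)[C@@H]1O[Si](CC)(CC)CC | intermediate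
23 | 1-[(1R,2S,3Z)-2-hydroxy-3-{4-[(1Z,2R,3S)-2-hydroxy-3-methyl-3-(4-methylpent-3-enoyl)cyclohexylidene]butylidene}-1-methylcyclohexyl]-4-methylpent-3-en-1-one (meso) | CC(C)=CCC(=O)[C@]1(C)CCC/C(=C/CC/C=C2/CCC[C@](C)(C(=O)CC=C(C)C)[C@@H]2O)[C@@H]1O | target

## Step count and least certain steps

Total step count: 15. Longest linear sequence: 12 steps (1, 2, 3, 4, 6, 8, 10, 11, 12, 13, 14, 15); steps 5, 7 and 9 form the second branch from 5, which joins at step 13. Any shortfall in the enantiopurity of 10 or 11 would appear in 18 as the C2-symmetric diastereomer, so the ketols 8 and 9 should be brought to full enantiopurity (recrystallisation may serve) before silylation.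

**Step 6 (key step; step 7 is its mirror-image run).** The most likely failure is that the C1–O bond ionises ahead of the methyl shift, because methyl is a poor migrating group and the oxirane is also an α,β-epoxy ketone. The cation could then be captured by 1,2-shift of the ring acyl carbon (ring contraction) or lose a proton to the diosphenol. Prolonged contact with the Lewis acid could also epimerise C2 or trigger retro-aldol cleavage. The fallback takes the ring carbonyl out of play. Setting out from 6, Luche reduction (NaBH4, CeCl3, MeOH) would give the epoxy diol (1S,2RS,6R)-6-(2-hydroxypropan-2-yl)-7-oxabicyclo[4.1.0]heptan-2-ol F1, either C3 epimer serving, which is an ordinary tertiary α-hydroxy epoxide. The same Lewis-acid rearrangement would give the keto diol 1-[(1R,2R,3RS)-2,3-dihydroxy-1-methylcyclohexyl]ethan-1-one F2. Chemoselective oxidation of the less hindered ring carbinol C3–OH of the vicinal diol (cationic Pd–neocuproine catalyst with O2) would return to the route at 8. For step 7 the same sequence sets out from 7 and runs through the enantiomeric epoxy diol (1R,2RS,6S)-6-(2-hydroxypropan-2-yl)-7-oxabicyclo[4.1.0]heptan-2-ol F3 and keto diol 1-[(1S,2S,3RS)-2,3-dihydroxy-1-methylcyclohexyl]ethan-1-one F4, returning at 9.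

**Step 4 (and its twin, step 5).** The most likely failure is slow conjugate addition of hydroperoxide to C1, which already carries the bulky tertiary carbinol, leading to incomplete conversion or poor facial control by the catalyst. The fallback replaces catalyst control by resolution. Setting out from 5, alkaline Weitz–Scheffer epoxidation (H2O2, NaOH, MeOH, 0 °C) would give 6 and 7 together as the racemate. Steps 6 and 8 are then run once on the racemate, and 10 is separated from 11 by preparative chromatography on a chiral stationary phase. Both antipodes are used, so nothing is discarded, and the route is rejoined at 10 and 11. No new compound is made.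

**Step 10.** The most likely failure is erosion of geometric control, because the quaternary C1 and the bulky silyl ether next to the carbonyl may override the α-alkoxy effect. Base-induced epimerisation at C2 and attack at the acetyl group are secondary risks. The fallback is a stepwise, stereospecific Horner–Wittig olefination. Alkaline hydrolysis of 12 would give (4-hydroxybutyl)diphenylphosphine oxide F5 with loss of benzene. Its dilithio derivative (n-BuLi, 2 equiv, THF, −78 °C) would add to the ring carbonyl of 10. The diastereomeric β-hydroxy phosphine oxides are separated. The isomer 1-[(1R,2R,3S)-3-[(1R)-1-(diphenylphosphoryl)-4-hydroxybutyl]-3-hydroxy-1-methyl-2-[(triethylsilyl)oxy]cyclohexyl]ethan-1-one F6, in which syn-elimination places C8 cis to C2, is treated with NaH in DMF. This would return to the route at 14; the unwanted diastereomers can be returned to 10 by base-induced reversal of the addition.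

**Step 13.** The risks of step 10 apply again. In addition, ylide 17 may be quenched by proton transfer from an acetyl group, or may attack its own acetyl carbonyl, since the Z alkene holds the chain near C9 (eight-membered ring closure). The fallback uses the same stereospecific logic. Setting out from 15, Michaelis–Arbuzov reaction with ethyl diphenylphosphinite would give 1-[(1R,2S,3Z)-3-[4-(diphenylphosphoryl)butylidene]-1-methyl-2-[(triethylsilyl)oxy]cyclohexyl]ethan-1-one F7. Its dianion (LDA, 2 equiv: enolate plus α-phosphoryl carbanion) would add to 11. After separation, the adduct 1-[(1R,2S,3Z)-3-{(4S)-4-(diphenylphosphoryl)-4-[(1R,2S,3S)-3-acetyl-1-hydroxy-3-methyl-2-[(triethylsilyl)oxy]cyclohexyl]butylidene}-1-methyl-2-[(triethylsilyl)oxy]cyclohexyl]ethan-1-one F8 is eliminated with NaH in DMF, returning to the route at 18.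

**Step 14.** The most likely failures are a second alkenylation at C10, palladium hydride-mediated migration of the new or the ring-exocyclic double bonds, and protonation of the dienolate at the γ-carbon to give the conjugated enone. The fallback builds the side chain by aldol chemistry. Setting out from 18, the bis(lithium enolate) (LDA, −78 °C) would add to 2-methylpropanal to give the bis-aldol 3-hydroxy-1-[(1R,2S,3Z)-3-{4-[(1Z,2R,3S)-3-(3-hydroxy-4-methylpentanoyl)-3-methyl-2-[(triethylsilyl)oxy]cyclohexylidene]butylidene}-1-methyl-2-[(triethylsilyl)oxy]cyclohexyl]-4-methylpentan-1-one F9 (carbinol epimers). Dehydration with the Burgess reagent would give the bis-(E)-enone (2E)-4-methyl-1-[(1R,2S,3Z)-1-methyl-3-{4-[(1Z,2R,3S)-3-methyl-3-[(2E)-4-methylpent-2-enoyl]-2-[(triethylsilyl)oxy]cyclohexylidene]butylidene}-2-[(triethylsilyl)oxy]cyclohexyl]pent-2-en-1-one F10. γ-Deprotonation (LDA, HMPA, −78 °C) would give the same dienolate 21, and kinetic protonation at C10 would return to the route at 22.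

## Further compounds

F1 | step 6 | (1S,2RS,6R)-6-(2-hydroxypropan-2-yl)-7-oxabicyclo[4.1.0]heptan-2-ol | CC(C)(O)[C@@]12CCCC(O)[C@@H]1O2
F2 | step 6 | 1-[(1R,2R,3RS)-2,3-dihydroxy-1-methylcyclohexyl]ethan-1-one | CC(=O)[C@]1(C)CCCC(O)[C@@H]1O
F3 | step 7 | (1R,2RS,6S)-6-(2-hydroxypropan-2-yl)-7-oxabicyclo[4.1.0]heptan-2-ol | CC(C)(O)[C@]12CCCC(O)[C@H]1O2
F4 | step 7 | 1-[(1S,2S,3RS)-2,3-dihydroxy-1-methylcyclohexyl]ethan-1-one | CC(=O)[C@@]1(C)CCCC(O)[C@H]1O
F0 | step 4 | none | none
F0 | step 5 | none | none
F5 | step 10 | (4-hydroxybutyl)diphenylphosphine oxide | OCCCCP(=O)(c1ccccc1)c1ccccc1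
F6 | step 10 | 1-[(1R,2R,3S)-3-[(1R)-1-(diphenylphosphoryl)-4-hydroxybutyl]-3-hydroxy-1-methyl-2-[(triethylsilyl)oxy]cyclohexyl]ethan-1-one | CC(=O)[C@]1(C)CCC[C@@](O)([C@@H](CCCO)P(=O)(c2ccccc2)c2ccccc2)[C@@H]1O[Si](CC)(CC)CC
F7 | step 13 | 1-[(1R,2S,3Z)-3-[4-(diphenylphosphoryl)butylidene]-1-methyl-2-[(triethylsilyl)oxy]cyclohexyl]ethan-1-one | CC(=O)[C@]1(C)CCC/C(=C/CCCP(=O)(c2ccccc2)c2ccccc2)[C@@H]1O[Si](CC)(CC)CC
F8 | step 13 | 1-[(1R,2S,3Z)-3-{(4S)-4-(diphenylphosphoryl)-4-[(1R,2S,3S)-3-acetyl-1-hydroxy-3-methyl-2-[(triethylsilyl)oxy]cyclohexyl]butylidene}-1-methyl-2-[(triethylsilyl)oxy]cyclohexyl]ethan-1-one | CC(=O)[C@]1(C)CCC/C(=C/CC[C@H](P(=O)(c2ccccc2)c2ccccc2)[C@@]2(O)CCC[C@](C)(C(C)=O)[C@@H]2O[Si](CC)(CC)CC)[C@@H]1O[Si](CC)(CC)CC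
F9 | step 14 | 3-hydroxy-1-[(1R,2S,3Z)-3-{4-[(1Z,2R,3S)-3-(3-hydroxy-4-methylpentanoyl)-3-methyl-2-[(triethylsilyl)oxy]cyclohexylidene]butylidene}-1-methyl-2-[(triethylsilyl)oxy]cyclohexyl]-4-methylpentan-1-one (carbinol epimers) | CC(C)C(O)CC(=O)[C@]1(C)CCC/C(=C/CC/C=C2/CCC[C@](C)(C(=O)CC(O)C(C)C)[C@@H]2O[Si](CC)(CC)CC)[C@@H]1O[Si](CC)(CC)CC
F10 | step 14 | (2E)-4-methyl-1-[(1R,2S,3Z)-1-methyl-3-{4-[(1Z,2R,3S)-3-methyl-3-[(2E)-4-methylpent-2-enoyl]-2-[(triethylsilyl)oxy]cyclohexylidene]butylidene}-2-[(triethylsilyl)oxy]cyclohexyl]pent-2-en-1-one | CC(C)/C=C/C(=O)[C@]1(C)CCC/C(=C/CC/C=C2/CCC[C@](C)(C(=O)/C=C/C(C)C)[C@@H]2O[Si](CC)(CC)CC)[C@@H]1O[Si](CC)(CC)CC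
A1 | alternative 1 | 1-[(1R,2S,3Z)-3-(2-bromoethylidene)-1-methyl-2-[(triethylsilyl)oxy]cyclohexyl]-4-methylpent-3-en-1-one | CC(C)=CCC(=O)[C@]1(C)CCC/C(=C/CBr)[C@@H]1O[Si](CC)(CC)CC
A2 | alternative 1 | 4-methyl-1-[(1S,2R,3Z)-1-methyl-3-[2-(phenylsulfonyl)ethylidene]-2-[(triethylsilyl)oxy]cyclohexyl]pent-3-en-1-one | CC(C)=CCC(=O)[C@@]1(C)CCC/C(=C/CS(=O)(=O)c2ccccc2)[C@H]1O[Si](CC)(CC)CC
A3 | alternative 2 | butane-1,4-diylbis(triphenylphosphonium) dibromide | [Br-].[Br-].C(CC[P+](c1ccccc1)(c1ccccc1)c1ccccc1)C[P+](c1ccccc1)(c1ccccc1)c1ccccc1
A4 | alternative 3 | (2Z,6Z)-2,7-bis(4,8-dimethyl-5-oxonon-7-en-1-yl)octa-2,6-dienedial (α-methyl centres epimerisable, not specified) | CC(C)=CCC(=O)C(C)CCC/C(C=O)=C/CC/C=C(/CCCC(C)C(=O)CC=C(C)C)C=O
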